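If you want to know how the two peaks will stand in the flask charged equally with starting material and partner, count how often the target has turned over, with every amount taken as a fraction of the charge.

| flask | starting material | partner | remark | time |
|---|---|---|---|---|
| dusk | 21 mM | 14 mM | run made earlier |  |
| midnight | 21 mM | 32 mM | run made earlier |  |
| summer | 32 mM | 21 mM | run made earlier |  |
| flask | 21 mM | 21.0 mM |  | 10 d |

| run | time / d | target / % | isomer of the product A / % |
|---|---|---|---|
| dusk | 1.67 | 21 | 4 |
| dusk | 3.00 | 19 | 6 |
| dusk | 5.00 | 15 | 6 |
| dusk | 6.00 | 14 | 8 |
| midnight | 1.67 | 41 | 8 |
| midnight | 3.00 | 31 | 11 |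
| midnight | 5.00 | 25 | 10 |
| midnight | 6.00 | 24 | 9 |
| summer | 1.67 | 26 | 6 |
| summer | 3.00 | 20 | 3 |
| summer | 5.00 | 13 | 7 |
| summer | 6.00 | 12 | 5 |

(each reading ± 1.5 percentage points)

- the numbers in the tables scatter by 1.5 percentage points (one standard deviation)

1. share of target in target plus isomer of the product A at 5.0 min
2. share of target in target plus isomer of the product A at 4.0 h
3. share of target in target plus isomer of the product A at 10 d

Read the target columns from first row to last. The dusk run falls at 0.0936 d⁻¹ and the midnight run at 0.124 d⁻¹. The summer run, richer in starting material, falls faster, at 0.179 d⁻¹. But the dusk and midnight runs, with the same charge of starting material, already differ by 1.32 times, so with a scatter of 1.5 percentage points on each reading I draw no order in starting material from these falls.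

The flask has the starting material of the dusk and midnight runs and a partner charge between theirs, so I take their mean, 0.109 d⁻¹. That gives 0.905 turnovers by 10 d. This turnover count, the fall constant times the days after the first reading, divides the target by e for each unit.

Interpolating the first row in partner gives 28.8 %, so the target should reach 11.6 %. The isomer of the product A does not follow it. Its mean in those two runs goes from 6.00 % to 8.50 %, a weak sign against a scatter of 1.5 points, and the summer run shows no such rise. Carried straight on, it reaches 10.8 %, so my share at 10 d is 51.9 %. The readings begin at 1.67 d, so I reckon nothing for the two early times.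

The forecast gives 87 %, 86 % and 60 %, on this ground: “so it does not collect the lost target”. Its late share stands above mine, and we part on the isomer of the product A, which it puts near 8 %.

The flask gives 96.6 %, 95.8 % and 48.9 %.

    starting material + partner ⇌ target (K = 85.0 M⁻¹, k = 6.50 M⁻¹ h⁻¹)
    starting material + partner ⇌ isomer of the product A (K = 140 M⁻¹, k = 0.230 M⁻¹ h⁻¹)
    target ⇌ isomer of the product B (K = 0.450, k = 0.0150 h⁻¹)
    partner → decomposed reagent (k = 0.00780 h⁻¹)
    starting material + target → side product (k = 0.260 M⁻¹ h⁻¹)

At 10 d the flask holds target 10.8 % against the reckoned 11.6 %, and isomer of the product A 11.2 % against 10.8 %. The neighbour flask takes 84 mM of starting material, with everything else as charged. Its partner equals 25.0 % of its charge of starting material, and the count of 0.905, carried over unchanged, brings this ceiling down to 10.1 %. The neighbour flask holds less target, 1.25 %, which from that ceiling is a count of 3.00, beside 2.88 % of the isomer of the product A, a share of 30.3 %.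

(The runs are calculated on assumed constants.)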